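**Plan**

- Retrosynthesis: the two catechol O–CH2Ph bonds are cut first, then the chroman O–CMe2 bond, which uncovers an ortho-(epoxyprenyl)phenol. The epoxide oxygen is then removed (back to the prenyl alkene), the furanone C2–CH2Ar bond is cut, and finally the furanone C2–C3 and O1–C5 bonds, giving an arylpyruvate and methyl glyoxylate.
- Forward: the furanone ring is made first (aldol–lactonisation, O-methylation), the prenylated benzyl arm is joined at C2, the prenyl alkene is epoxidised, the dihydropyran ring is closed in the penultimate step, and the benzyl ethers are removed last.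
- Feature that allows the key step: in the chroman ring the ether oxygen sits on the CMe2 carbon, and that carbon is the direct neighbour of the CH(OH) carbon. This is what an ortho-prenyl epoxide leaves behind when the phenol oxygen opens it at the tertiary carbon.
- Stereochemistry: the furanone C2 (S) comes from the chiral ammonium ion pair in the phase-transfer benzylation. The carbinol carbon (S) comes from an ent-Shi epoxidation and passes through the ring closure unchanged.
- Furanone locants used throughout: O1, C2 (quaternary, CO2Me), C3 (aryl), C4 (OMe), C5 (C=O).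

Key step: step 12

Assumption: the catalyst antipode in step 9 that leads to (S)-16 cannot be predicted from a model and is fixed by a test run with both commercial antipodes; 5 is drawn as the keto tautomer although it should be largely enolised, and 8 and 9 are racemic.

Step 1
Reactants: 1 3,4-bis(benzyloxy)benzaldehyde; 2 methyl 2-[(tert-butoxycarbonyl)amino]-2-(dimethoxyphosphoryl)acetate
Product: 3 methyl (Z)-3-[3,4-bis(benzyloxy)phenyl]-2-[(tert-butoxycarbonyl)amino]prop-2-enoate
Conditions: DBU, CH2Cl2, 0 °C → rt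
Reagents that add atoms: none
Why: Horner–Wadsworth–Emmons olefination of a phosphonoglycinate with an aromatic aldehyde should give the Z-dehydroamino ester cleanly, and its geometry is immaterial because the alkene is hydrolysed next.

Step 2
Reactants: 3 methyl (Z)-3-[3,4-bis(benzyloxy)phenyl]-2-[(tert-butoxycarbonyl)amino]prop-2-enoate
Product: 5 methyl 3-[3,4-bis(benzyloxy)phenyl]-2-oxopropanoate, via enamine ester 4 (not isolated)
Conditions: TFA/CH2Cl2 (1:4), 0 °C; then THF/H2O, rt
Reagents that add atoms: water, O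
Why: Acidolysis of the Boc carbamate releases the primary enamine, which tautomerises to the alpha-imino ester and is hydrolysed to the alpha-keto ester (enamide-to-pyruvate hydrolysis) under conditions that should spare the benzyl ethers.

Step 3
Reactants: 5 methyl 3-[3,4-bis(benzyloxy)phenyl]-2-oxopropanoate; 6 methyl glyoxylate
Product: 8 methyl 3-[3,4-bis(benzyloxy)phenyl]-4-hydroxy-5-oxo-2,5-dihydrofuran-2-carboxylate, via aldol adduct 7 (not isolated)
Conditions: 6 (2 equiv), Et3N, CH2Cl2, 0 °C → rt; then 1 M HCl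
Reagents that add atoms: none
Why: Crossed aldol addition of the enolised keto ester to the non-enolisable, far more electrophilic glyoxylate, then lactonisation of the new hydroxyl onto the keto-ester carbonyl and enolisation, is the standard isotetronic acid synthesis; C2 forms racemic and is fixed only in step 9.

Step 4
Reactants: 8 methyl 3-[3,4-bis(benzyloxy)phenyl]-4-hydroxy-5-oxo-2,5-dihydrofuran-2-carboxylate
Product: 9 methyl 3-[3,4-bis(benzyloxy)phenyl]-4-methoxy-5-oxo-2,5-dihydrofuran-2-carboxylate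
Conditions: TMSCHN2, MeOH/toluene, 0 °C → rt
Reagents that add atoms: (trimethylsilyl)diazomethane, C[Si](C)(C)C=[N+]=[N-]
Why: The acidic enol is O-methylated by the diazoalkane (diazomethane-type methylation) without base, so the acidic C2–H and both ester groups should stay untouched.

Step 5
Reactants: 10 4-hydroxybenzaldehyde; 11 prenyl bromide
Product: 12 4-hydroxy-3-(3-methylbut-2-en-1-yl)benzaldehyde
Conditions: aq. KOH (1 equiv), rt
Reagents that add atoms: none
Why: In water the hydrogen-bonded phenoxide reacts through its free ortho carbon (ortho C-alkylation of a phenoxide, SN2 at the primary allylic carbon), the para position being blocked by the formyl group.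

Step 6
Reactants: 12 4-hydroxy-3-(3-methylbut-2-en-1-yl)benzaldehyde
Product: 13 3-(3-methylbut-2-en-1-yl)-4-[(triisopropylsilyl)oxy]benzaldehyde
Conditions: TIPSCl, imidazole, DMF, rt
Reagents that add atoms: triisopropylsilyl chloride, CC(C)[Si](Cl)(C(C)C)C(C)C
Why: Routine phenol silylation; the bulky TIPS ether should withstand the carbonate base of step 9 and the basic medium of step 10 and still be cleaved by fluoride.

Step 7
Reactants: 13 3-(3-methylbut-2-en-1-yl)-4-[(triisopropylsilyl)oxy]benzaldehyde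
Product: 14 {3-(3-methylbut-2-en-1-yl)-4-[(triisopropylsilyl)oxy]phenyl}methanol
Conditions: NaBH4, MeOH, 0 °C
Reagents that add atoms: none
Why: Chemoselective borohydride reduction of the aldehyde; the alkene and the silyl ether are inert.

Step 8
Reactants: 14 {3-(3-methylbut-2-en-1-yl)-4-[(triisopropylsilyl)oxy]phenyl}methanol
Product: 15 [4-(bromomethyl)-2-(3-methylbut-2-en-1-yl)phenoxy]triisopropylsilane
Conditions: CBr4, PPh3, CH2Cl2, 0 °C; used at once
Reagents that add atoms: tetrabromomethane, BrC(Br)(Br)Br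
Why: The Appel reaction converts the benzylic alcohol into the bromide under neutral conditions, avoiding HBr that would add to the prenyl alkene.

Step 9
Reactants: 9 methyl 3-[3,4-bis(benzyloxy)phenyl]-4-methoxy-5-oxo-2,5-dihydrofuran-2-carboxylate; 15 [4-(bromomethyl)-2-(3-methylbut-2-en-1-yl)phenoxy]triisopropylsilane
Product: 16 methyl (2S)-3-[3,4-bis(benzyloxy)phenyl]-4-methoxy-2-({3-(3-methylbut-2-en-1-yl)-4-[(triisopropylsilyl)oxy]phenyl}methyl)-5-oxo-2,5-dihydrofuran-2-carboxylate
Conditions: (S,S)-3,4,5-trifluorophenyl-NAS bromide (3 mol %), solid K2CO3, toluene, −20 °C, Ar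
Reagents that add atoms: none
Why: Proposed new method: carbonate removes the C2–H (alpha to the ester, gamma to the lactone carbonyl) to give a 2-oxidofuran that pairs with the C2-symmetric spiro ammonium ion, which should shield one face so that 15 attacks C2 from the other and sets the (S)-quaternary centre; C2 is expected to react in preference to C4 or oxygen because it is the ester alpha-carbon of a loose ammonium ion pair and its alkylation restores the conjugated butenolide; the closest known reactions are chiral phase-transfer benzylations of alpha-substituted beta-keto esters and of azlactone-type heteroaromatic enolates to quaternary stereocentres.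

Step 10
Reactants: 16 methyl (2S)-3-[3,4-bis(benzyloxy)phenyl]-4-methoxy-2-({3-(3-methylbut-2-en-1-yl)-4-[(triisopropylsilyl)oxy]phenyl}methyl)-5-oxo-2,5-dihydrofuran-2-carboxylate
Product: 17 methyl (2S)-3-[3,4-bis(benzyloxy)phenyl]-2-({3-{[(2S)-3,3-dimethyloxiran-2-yl]methyl}-4-[(triisopropylsilyl)oxy]phenyl}methyl)-4-methoxy-5-oxo-2,5-dihydrofuran-2-carboxylate
Conditions: L-fructose-derived Shi ketone (ent-Shi ketone, 0.3 equiv), Oxone (2KHSO5·KHSO4·K2SO4), K2CO3, Bu4NHSO4, MeCN/dimethoxymethane/aq. Na2B4O7 buffer, 0 °C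
Reagents that add atoms: potassium peroxymonosulfate, [K+].[O-]S(=O)(=O)OO
Why: In the Shi epoxidation the chiral dioxirane transfers oxygen through a spiro transition state to the electron-rich trisubstituted prenyl alkene only (the tetrasubstituted, acceptor-substituted butenolide alkene is inert), and the L-fructose-derived ketone should give the (S)-epoxide, the mirror image of the (R)-epoxide expected from the D-fructose-derived ketone with this alkene type.

Step 11
Reactants: 17 methyl (2S)-3-[3,4-bis(benzyloxy)phenyl]-2-({3-{[(2S)-3,3-dimethyloxiran-2-yl]methyl}-4-[(triisopropylsilyl)oxy]phenyl}methyl)-4-methoxy-5-oxo-2,5-dihydrofuran-2-carboxylate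
Product: 18 methyl (2S)-3-[3,4-bis(benzyloxy)phenyl]-2-[(3-{[(2S)-3,3-dimethyloxiran-2-yl]methyl}-4-hydroxyphenyl)methyl]-4-methoxy-5-oxo-2,5-dihydrofuran-2-carboxylate
Conditions: TBAF, AcOH (1.5 equiv per fluoride), THF, 0 °C; crude product taken on directly
Reagents that add atoms: none
Why: Fluoride cleaves the aryl Si–O bond (desilylation) while the acetic acid buffer protonates the phenoxide as it is released, which should suppress the base-mediated 5-exo attack on the secondary epoxide carbon.

Step 12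
Reactants: 18 methyl (2S)-3-[3,4-bis(benzyloxy)phenyl]-2-[(3-{[(2S)-3,3-dimethyloxiran-2-yl]methyl}-4-hydroxyphenyl)methyl]-4-methoxy-5-oxo-2,5-dihydrofuran-2-carboxylate
Product: 19 methyl (2S)-3-[3,4-bis(benzyloxy)phenyl]-2-{[(3S)-3-hydroxy-2,2-dimethyl-3,4-dihydro-2H-chromen-6-yl]methyl}-4-methoxy-5-oxo-2,5-dihydrofuran-2-carboxylate
Conditions: CSA (0.2 equiv), CH2Cl2, 0 °C → rt
Reagents that add atoms: none
Why: CSA protonates the epoxide oxygen, the C–O bond to the gem-dimethyl carbon is polarised, and the neighbouring phenol oxygen attacks that tertiary carbon to form the O–CMe2 bond, after which proton loss gives the chromanol. The closest known reaction type is the acid-mediated cyclisation of ortho-(epoxyprenyl)phenols to 3-hydroxy-2,2-dimethylchromans. The dihydropyran ring closes in a 6-endo-tet mode. No new stereocentre is created: the C–O bond at the secondary epoxide carbon is never broken, so the (S)-epoxide carbon becomes the (S)-carbinol carbon, and the quaternary C2 is a spectator. The step needs 6-endo to win over 5-exo opening, and this should be secured by the two methyl groups, which stabilise positive charge at the tertiary carbon under Brønsted acid in a base-free, non-nucleophilic medium. The enol-ether butenolide, the methyl ester and the benzyl ethers should tolerate catalytic CSA at this temperature.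

Step 13
Reactants: 19 methyl (2S)-3-[3,4-bis(benzyloxy)phenyl]-2-{[(3S)-3-hydroxy-2,2-dimethyl-3,4-dihydro-2H-chromen-6-yl]methyl}-4-methoxy-5-oxo-2,5-dihydrofuran-2-carboxylate
Product: 20 methyl (2S)-3-(3,4-dihydroxyphenyl)-2-{[(3S)-3-hydroxy-2,2-dimethyl-3,4-dihydro-2H-chromen-6-yl]methyl}-4-methoxy-5-oxo-2,5-dihydrofuran-2-carboxylate
Conditions: H2 (1 atm), 10% Pd/C, EtOAc/MeOH, rt
Reagents that add atoms: none
Why: Hydrogenolysis of the two aryl benzyl ethers over palladium on carbon; the tetrasubstituted butenolide alkene, the chroman ether and the tertiary allylic lactone C–O bond should not be reduced under one atmosphere of hydrogen.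

**Compound list**

1 | 3,4-bis(benzyloxy)benzaldehyde | O=Cc1ccc(OCc2ccccc2)c(OCc2ccccc2)c1 | starting material
2 | methyl 2-[(tert-butoxycarbonyl)amino]-2-(dimethoxyphosphoryl)acetate (racemic Boc-alpha-phosphonoglycine trimethyl ester) | COC(=O)C(NC(=O)OC(C)(C)C)P(=O)(OC)OC | starting material
3 | methyl (Z)-3-[3,4-bis(benzyloxy)phenyl]-2-[(tert-butoxycarbonyl)amino]prop-2-enoate | COC(=O)/C(NC(=O)OC(C)(C)C)=C/c1ccc(OCc2ccccc2)c(OCc2ccccc2)c1 | intermediate
4 | methyl 2-amino-3-[3,4-bis(benzyloxy)phenyl]prop-2-enoate (enamine ester, not isolated) | COC(=O)C(N)=Cc1ccc(OCc2ccccc2)c(OCc2ccccc2)c1 | intermediate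
5 | methyl 3-[3,4-bis(benzyloxy)phenyl]-2-oxopropanoate | COC(=O)C(=O)Cc1ccc(OCc2ccccc2)c(OCc2ccccc2)c1 | intermediate
6 | methyl glyoxylate | COC(=O)C=O | starting material
7 | dimethyl 3-[3,4-bis(benzyloxy)phenyl]-2-hydroxy-4-oxopentanedioate (aldol adduct, diastereomer mixture, not isolated) | COC(=O)C(O)C(C(=O)C(=O)OC)c1ccc(OCc2ccccc2)c(OCc2ccccc2)c1 | intermediate
8 | methyl 3-[3,4-bis(benzyloxy)phenyl]-4-hydroxy-5-oxo-2,5-dihydrofuran-2-carboxylate (racemic) | COC(=O)C1OC(=O)C(O)=C1c1ccc(OCc2ccccc2)c(OCc2ccccc2)c1 | intermediate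
9 | methyl 3-[3,4-bis(benzyloxy)phenyl]-4-methoxy-5-oxo-2,5-dihydrofuran-2-carboxylate (racemic) | COC(=O)C1OC(=O)C(OC)=C1c1ccc(OCc2ccccc2)c(OCc2ccccc2)c1 | intermediate
10 | 4-hydroxybenzaldehyde | O=Cc1ccc(O)cc1 | starting material
11 | prenyl bromide (1-bromo-3-methylbut-2-ene) | CC(C)=CCBr | starting material
12 | 4-hydroxy-3-(3-methylbut-2-en-1-yl)benzaldehyde | CC(C)=CCc1cc(C=O)ccc1O | intermediate
13 | 3-(3-methylbut-2-en-1-yl)-4-[(triisopropylsilyl)oxy]benzaldehyde | CC(C)=CCc1cc(C=O)ccc1O[Si](C(C)C)(C(C)C)C(C)C | intermediate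
14 | {3-(3-methylbut-2-en-1-yl)-4-[(triisopropylsilyl)oxy]phenyl}methanol | CC(C)=CCc1cc(CO)ccc1O[Si](C(C)C)(C(C)C)C(C)C | intermediate
15 | [4-(bromomethyl)-2-(3-methylbut-2-en-1-yl)phenoxy]triisopropylsilane | CC(C)=CCc1cc(CBr)ccc1O[Si](C(C)C)(C(C)C)C(C)C | intermediate
16 | methyl (2S)-3-[3,4-bis(benzyloxy)phenyl]-4-methoxy-2-({3-(3-methylbut-2-en-1-yl)-4-[(triisopropylsilyl)oxy]phenyl}methyl)-5-oxo-2,5-dihydrofuran-2-carboxylate | COC(=O)[C@@]1(Cc2ccc(O[Si](C(C)C)(C(C)C)C(C)C)c(CC=C(C)C)c2)OC(=O)C(OC)=C1c1ccc(OCc2ccccc2)c(OCc2ccccc2)c1 | intermediate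
17 | methyl (2S)-3-[3,4-bis(benzyloxy)phenyl]-2-({3-{[(2S)-3,3-dimethyloxiran-2-yl]methyl}-4-[(triisopropylsilyl)oxy]phenyl}methyl)-4-methoxy-5-oxo-2,5-dihydrofuran-2-carboxylate | COC(=O)[C@@]1(Cc2ccc(O[Si](C(C)C)(C(C)C)C(C)C)c(C[C@@H]3OC3(C)C)c2)OC(=O)C(OC)=C1c1ccc(OCc2ccccc2)c(OCc2ccccc2)c1 | intermediate
18 | methyl (2S)-3-[3,4-bis(benzyloxy)phenyl]-2-[(3-{[(2S)-3,3-dimethyloxiran-2-yl]methyl}-4-hydroxyphenyl)methyl]-4-methoxy-5-oxo-2,5-dihydrofuran-2-carboxylate | COC(=O)[C@@]1(Cc2ccc(O)c(C[C@@H]3OC3(C)C)c2)OC(=O)C(OC)=C1c1ccc(OCc2ccccc2)c(OCc2ccccc2)c1 | intermediate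
19 | methyl (2S)-3-[3,4-bis(benzyloxy)phenyl]-2-{[(3S)-3-hydroxy-2,2-dimethyl-3,4-dihydro-2H-chromen-6-yl]methyl}-4-methoxy-5-oxo-2,5-dihydrofuran-2-carboxylate | COC(=O)[C@@]1(Cc2ccc3c(c2)C[C@H](O)C(C)(C)O3)OC(=O)C(OC)=C1c1ccc(OCc2ccccc2)c(OCc2ccccc2)c1 | intermediate
20 | methyl (2S)-3-(3,4-dihydroxyphenyl)-2-{[(3S)-3-hydroxy-2,2-dimethyl-3,4-dihydro-2H-chromen-6-yl]methyl}-4-methoxy-5-oxo-2,5-dihydrofuran-2-carboxylate | COC(=O)[C@@]1(Cc2ccc3c(c2)C[C@H](O)C(C)(C)O3)OC(=O)C(OC)=C1c1ccc(O)c(O)c1 | target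

**Step count**

Total: 13 steps. Longest linear sequence: 9 steps (steps 1–4, then 9–13; the bromide arm, steps 5–8 then 9–13, is equally long).

**Steps most likely to fail**

Step 9. The ion pair may discriminate the two faces of the furanolate poorly, and the ambident anion may take the benzyl group at the methoxy-bearing C4 or on oxygen instead of at C2. The fallback builds the quaternary carbon before the ring with known reactions; it sets out from 1 and 15 and returns at 16.
- Roskamp homologation of 1 (methyl diazoacetate, NbCl5 cat., CH2Cl2) would give methyl 3-[3,4-bis(benzyloxy)phenyl]-3-oxopropanoate F1.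
- C-alkylation of F1 with 15 (K2CO3, acetone) would give methyl 2-[3,4-bis(benzyloxy)benzoyl]-3-{3-(3-methylbut-2-en-1-yl)-4-[(triisopropylsilyl)oxy]phenyl}propanoate F2, with unambiguous connectivity.
- Enolate hydroxylation with an enantiopure (camphorsulfonyl)oxaziridine (NaHMDS, THF, −78 °C; antipode chosen for the S product) would give methyl (2S)-2-[3,4-bis(benzyloxy)benzoyl]-2-hydroxy-3-{3-(3-methylbut-2-en-1-yl)-4-[(triisopropylsilyl)oxy]phenyl}propanoate F3.
- Acylation with methoxyacetyl chloride (pyridine, DMAP) would give methyl (2S)-2-[3,4-bis(benzyloxy)benzoyl]-2-[(methoxyacetyl)oxy]-3-{3-(3-methylbut-2-en-1-yl)-4-[(triisopropylsilyl)oxy]phenyl}propanoate F4.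
- DBU in MeCN would then close the ring by intramolecular aldol condensation, the established construction of 3-alkoxy-4-aryl-5,5-disubstituted furanones, to reach 16. Any residual minor enantiomer would be removed on a chiral stationary phase.

Step 12. Closure through the secondary epoxide carbon (5-exo, to a 2-(2-hydroxypropan-2-yl)dihydrobenzofuran) or a 1,2-hydride shift of the developing tertiary cation to a ketone may compete with the 6-endo closure. The fallback forms the O–CMe2 bond by a different, regiochemically unambiguous ring closure; it sets out from 16 and returns at 20.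
- Desilylation of 16 (TBAF, THF) would give methyl (2S)-3-[3,4-bis(benzyloxy)phenyl]-2-{[4-hydroxy-3-(3-methylbut-2-en-1-yl)phenyl]methyl}-4-methoxy-5-oxo-2,5-dihydrofuran-2-carboxylate F5.
- Oxidative cyclisation with DDQ (toluene, 80 °C; ortho-quinone methide, then 6π-electrocyclisation) would give methyl (2S)-3-[3,4-bis(benzyloxy)phenyl]-2-[(2,2-dimethyl-2H-chromen-6-yl)methyl]-4-methoxy-5-oxo-2,5-dihydrofuran-2-carboxylate F6.
- Jacobsen epoxidation with the (S,S)-antipode of [N,N'-bis(3,5-di-tert-butylsalicylidene)cyclohexane-1,2-diaminato]manganese chloride (NaOCl, 4-phenylpyridine N-oxide, CH2Cl2, 0 °C) would give methyl (2S)-3-[3,4-bis(benzyloxy)phenyl]-2-{[(3S,4S)-3,4-epoxy-2,2-dimethyl-3,4-dihydro-2H-chromen-6-yl]methyl}-4-methoxy-5-oxo-2,5-dihydrofuran-2-carboxylate F7.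
- Hydrogenolysis (H2, Pd/C, EtOAc) would cleave the benzylic C4–O bond of the epoxide and both benzyl ethers in one operation to give 20.

Step 5. O-Prenylation and double alkylation may outrun ortho C-alkylation of the phenoxide. The fallback installs the prenyl group by cross-coupling; it sets out from 10 and returns at 13.
- Bromination of 10 (Br2, AcOH) would give 3-bromo-4-hydroxybenzaldehyde F8.
- Silylation (TIPSCl, imidazole, DMF) would give 3-bromo-4-[(triisopropylsilyl)oxy]benzaldehyde F9.
- Stille coupling with tributyl(3-methylbut-2-en-1-yl)stannane (Pd(PPh3)4, DMF, 90 °C) would deliver the prenyl group through its tin-bearing carbon to give 13.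

**Further compounds**

F1 | step 9 | methyl 3-[3,4-bis(benzyloxy)phenyl]-3-oxopropanoate | COC(=O)CC(=O)c1ccc(OCc2ccccc2)c(OCc2ccccc2)c1
F2 | step 9 | methyl 2-[3,4-bis(benzyloxy)benzoyl]-3-{3-(3-methylbut-2-en-1-yl)-4-[(triisopropylsilyl)oxy]phenyl}propanoate (racemic) | COC(=O)C(Cc1ccc(O[Si](C(C)C)(C(C)C)C(C)C)c(CC=C(C)C)c1)C(=O)c1ccc(OCc2ccccc2)c(OCc2ccccc2)c1
F3 | step 9 | methyl (2S)-2-[3,4-bis(benzyloxy)benzoyl]-2-hydroxy-3-{3-(3-methylbut-2-en-1-yl)-4-[(triisopropylsilyl)oxy]phenyl}propanoate | COC(=O)[C@@](C(=O)c1ccc(OCc2ccccc2)c(OCc2ccccc2)c1)(Cc1ccc(O[Si](C(C)C)(C(C)C)C(C)C)c(CC=C(C)C)c1)O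
F4 | step 9 | methyl (2S)-2-[3,4-bis(benzyloxy)benzoyl]-2-[(methoxyacetyl)oxy]-3-{3-(3-methylbut-2-en-1-yl)-4-[(triisopropylsilyl)oxy]phenyl}propanoate | COC(=O)[C@@](C(=O)c1ccc(OCc2ccccc2)c(OCc2ccccc2)c1)(Cc1ccc(O[Si](C(C)C)(C(C)C)C(C)C)c(CC=C(C)C)c1)OC(=O)COC
F5 | step 12 | methyl (2S)-3-[3,4-bis(benzyloxy)phenyl]-2-{[4-hydroxy-3-(3-methylbut-2-en-1-yl)phenyl]methyl}-4-methoxy-5-oxo-2,5-dihydrofuran-2-carboxylate | COC(=O)[C@@]1(Cc2ccc(O)c(CC=C(C)C)c2)OC(=O)C(OC)=C1c1ccc(OCc2ccccc2)c(OCc2ccccc2)c1
F6 | step 12 | methyl (2S)-3-[3,4-bis(benzyloxy)phenyl]-2-[(2,2-dimethyl-2H-chromen-6-yl)methyl]-4-methoxy-5-oxo-2,5-dihydrofuran-2-carboxylate | COC(=O)[C@@]1(Cc2ccc3c(c2)C=CC(C)(C)O3)OC(=O)C(OC)=C1c1ccc(OCc2ccccc2)c(OCc2ccccc2)c1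
F7 | step 12 | methyl (2S)-3-[3,4-bis(benzyloxy)phenyl]-2-{[(3S,4S)-3,4-epoxy-2,2-dimethyl-3,4-dihydro-2H-chromen-6-yl]methyl}-4-methoxy-5-oxo-2,5-dihydrofuran-2-carboxylate | COC(=O)[C@@]1(Cc2ccc3c(c2)[C@@H]4O[C@@H]4C(C)(C)O3)OC(=O)C(OC)=C1c1ccc(OCc2ccccc2)c(OCc2ccccc2)c1
F8 | step 5 | 3-bromo-4-hydroxybenzaldehyde | O=Cc1ccc(O)c(Br)c1
F9 | step 5 | 3-bromo-4-[(triisopropylsilyl)oxy]benzaldehyde | O=Cc1ccc(O[Si](C(C)C)(C(C)C)C(C)C)c(Br)c1
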